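| flask | starting material | free catalyst | remark | time |
|---|---|---|---|---|
| elm | 1.1 M | 7.1 mM | run made earlier |  |
| autumn | 1.0 M | 7.1 mM |  | 15 h |
| dawn | 0.30 M | 2.5 mM |  | 8.0 h |

elm run (percent of the starting material charged)

| time / h | target / % | starting material / % |
|---|---|---|
| 0.667 | 9.0 | 89.9 |
| 1.33 | 13.6 | 85.3 |
| 2.00 | 20.9 | 79.0 |
| 3.00 | 29.3 | 69.9 |
| 5.00 | 39.2 | 58.4 |
| 10.0 | 52.5 | 39.1 |

(readings scatter by 1 percentage point)

- reactions considered so far: starting material <-> target; target + free catalyst <-> isomer of the product + free catalyst; 2 free catalyst -> spent catalyst A; free catalyst -> spent catalyst B
- no earlier run changes the charge of free catalyst; that part of a forecast is a guess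

1. the flask that ends with the higher amount of target, in percent of the starting material charged, or "neither" when 2 percentage points or less lies between them (autumn / dawn / neither)
2. final target, as a percentage of the starting material charged, in autumn
3. final target, as a percentage of the starting material charged, in dawn

Slowness is what the elm run shows first, and a half-life puts a number on it. A first-order step running both ways, as starting material to target is taken to be here, closes the gap between c(starting material) and its end value by the same factor in each equal stretch of time, and its percent curve is the same for any charge. From the charge to 5.00 h and on to 10.0 h, the elm readings of starting material fall by 42 percentage points and then 19 points, a factor of 0.464, so the gap halves every 4.51 h, the relaxation half-life, and its end value reads near 22.4%, both with the scatter of the readings.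

How far does each flask get? Autumn runs 3.32 half-lives and dawn 1.77, leaving 30.1% and 45.1% of starting material, so autumn has converted 15 points more.

Can isomer take that lead back? The amount missing from the elm sum of starting material and target, read as isomer, grows from 2.40% at 5.00 h to 8.40% at 10.0 h. At that pace autumn is reckoned to reach 14.4%, less than the lead, while dawn is charged 2.96%, the elm amount at 10.0 h scaled by the catalyst charge as a guess. This reckoning gives 55.5% against 51.9%, a lead of 3.5 points, wider than the margin.

The forecast names autumn, with 56% (52% to 60%) and 52% (48% to 55%): “Autumn leads by about 4 points, though this is uncertain.”

Autumn ends at 58.0% and dawn at 50.3%, so autumn leads, with starting material at 32.3% and 45.3% against the reckoned 30.1% and 45.1%.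

    starting material ⇌ target (K = 2.30, k = 0.130 /h)
    target + free catalyst ⇌ isomer of the product + free catalyst, rate k2*[free catalyst]*[target] forward; the back reaction follows from the equilibrium constant (K = 1.80, k = 22.0 /M/h)
    2 free catalyst → spent catalyst A (k = 40.0 /M/h)
    free catalyst → spent catalyst B (k = 0.140 /h)

In autumn the half-life of free catalyst by its loss to spent catalyst B alone, 5.0 h, is shorter than the run, and at 15.0 h free catalyst stands at 2.69% of its charge, with isomer at 9.73% against the 14.4% of the elm pace. For the dawn flask read at 15 h, the relaxation half-life of 4.51 h gives 30.1% of starting material; the computed flask holds 33%, with target at 60.5%.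

The earlier runs and the new flask stem from a simulated flask from invented constants, and the scatter is random.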